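**Strategy.** Everything rests on the bond between chroman C4 and the side-chain CH2. C4 is benzylic to ring A and is flanked by three donor oxygens (O1 through C8a, the oxygen at C5, the methoxy group at C7), so a (2R)-flavan-4-ol ionises to a cation that is an O-alkylated ortho-quinone methide. In one operation a silyl dienol ether of a 4-arylbut-3-en-2-one adds to it through its CH2 terminus, joining the flavan and arylbutanoid halves, while the C2 aryl group steers the attack to the 2,4-trans chroman. The precursors are a flavan-4-ol that already carries the C8 acetyl group and a 2-silyloxydiene; the enone left behind lets a CBS reduction set the carbinol.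

Key step: step 8

Remark on the chemistry: 9 is carried as the mixture of its C4 epimers, because both ionise to the same cation. The C4 descriptor reads R in 14 and S from 15 onward only because the CIP ranking of the side chain changes; the spatial arrangement (2,4-trans) is the same throughout.

**Route**

Step 1
Reactants: 1 1-(2,4-dihydroxy-6-methoxyphenyl)ethan-1-one
Product: 2 1-[4-(benzyloxy)-2-hydroxy-6-methoxyphenyl]ethan-1-one
Conditions: BnBr, K2CO3, acetone, reflux
Reagents that add atoms: benzyl bromide, BrCc1ccccc1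
Why: Williamson etherification is selective for the 4-OH, the only phenol not hydrogen-bonded to the acetyl group, so the 2-OH stays free to become O1.

Step 2
Reactants: 3 4-formylphenyl acetate
Product: 5 4-[(1S)-1-hydroxybut-3-en-1-yl]phenyl acetate, via pinacol borate ester 4 (not isolated)
Conditions: allylB(pin), (S)-3,3'-bis(2,4,6-triisopropylphenyl)-1,1'-binaphthyl-2,2'-diyl hydrogen phosphate (5 mol%), toluene, −30 °C; aqueous work-up
Reagents that add atoms: allylboronic acid pinacol ester, C=CCB1OC(C)(C)C(C)(C)O1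
Why: Chiral phosphoric acid-catalysed allylboration through a chair-like six-membered transition state, with the (S)-acid selected to deliver the allyl group to the Si face of the aryl aldehyde and so give the (S)-carbinol, the future C2 after inversion.

Step 3
Reactants: 2 1-[4-(benzyloxy)-2-hydroxy-6-methoxyphenyl]ethan-1-one; 5 4-[(1S)-1-hydroxybut-3-en-1-yl]phenyl acetate
Product: 6 4-[(1R)-1-[2-acetyl-5-(benzyloxy)-3-methoxyphenoxy]but-3-en-1-yl]phenyl acetate
Conditions: PPh3, DIAD, toluene, 0 → 25 °C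
Reagents that add atoms: none
Why: Mitsunobu etherification with SN2 inversion turns the (S)-carbinol into the (R)-aryl ether (the C2–O1 bond), the electron-poor 4-acetoxyphenyl group suppressing SN1 racemisation and the single free phenol of 2 fixing the regiochemistry.

Step 4
Reactants: 6 4-[(1R)-1-[2-acetyl-5-(benzyloxy)-3-methoxyphenoxy]but-3-en-1-yl]phenyl acetate
Product: 8 4-[(1R)-1-[2-acetyl-5-(benzyloxy)-3-methoxyphenoxy]-3-oxopropyl]phenyl acetate, via secondary ozonide 7 (not isolated)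
Conditions: O3, CH2Cl2, −78 °C (Sudan Red 7B end point); PPh3, −78 → 25 °C; used directly
Reagents that add atoms: ozone, [O-][O+]=O
Why: Ozonolysis with neutral reductive work-up cleaves the terminal alkene, which reacts far faster than the acyl-deactivated arenes, and leaves the aldehyde carbon that becomes C4.

Step 5
Reactants: 8 4-[(1R)-1-[2-acetyl-5-(benzyloxy)-3-methoxyphenoxy]-3-oxopropyl]phenyl acetate
Product: 9 4-[(2R)-8-acetyl-5-(benzyloxy)-4-hydroxy-7-methoxy-3,4-dihydro-2H-chromen-2-yl]phenyl acetate (both C4 epimers)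
Conditions: Me2AlCl (3 equiv), CH2Cl2, −78 → −20 °C; aq. potassium sodium tartrate
Reagents that add atoms: none
Why: Intramolecular Friedel–Crafts hydroxyalkylation closes the six-membered ring at the only free position ortho to the ether oxygen (activated by the ortho benzyloxy and para methoxy groups), Me2AlCl acting as Lewis acid and proton scavenger so that the benzylic alcohol is not ionised further; the C4 configuration is irrelevant.

Step 6
Reactants: 10 (3E)-4-(4-hydroxyphenyl)but-3-en-2-one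
Product: 11 4-[(1E)-3-oxobut-1-en-1-yl]phenyl acetate
Conditions: Ac2O, pyridine, CH2Cl2, 0 → 25 °C
Reagents that add atoms: acetic anhydride, CC(=O)OC(C)=O
Why: Simple O-acetylation gives the phenol the same neutral-labile protecting group as the other fragment.

Step 7
Reactants: 11 4-[(1E)-3-oxobut-1-en-1-yl]phenyl acetate
Product: 12 4-[(1E)-3-[(tert-butyldimethylsilyl)oxy]buta-1,3-dien-1-yl]phenyl acetate
Conditions: TBSOTf, Et3N, CH2Cl2, 0 °C
Reagents that add atoms: tert-butyldimethylsilyl trifluoromethanesulfonate, CC(C)(C)[Si](C)(C)OS(=O)(=O)C(F)(F)F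
Why: Soft enolisation and O-silylation of the methyl ketone (the methyl group is the only enolisable position) gives the 2-silyloxydiene, a ketone much faster to silylate than the aryl acetate.

Step 8
Reactants: 9 4-[(2R)-8-acetyl-5-(benzyloxy)-4-hydroxy-7-methoxy-3,4-dihydro-2H-chromen-2-yl]phenyl acetate (both C4 epimers); 12 4-[(1E)-3-[(tert-butyldimethylsilyl)oxy]buta-1,3-dien-1-yl]phenyl acetate
Product: 14 4-[(2R,4R)-8-acetyl-4-[(3E)-4-(4-acetoxyphenyl)-2-oxobut-3-en-1-yl]-5-(benzyloxy)-7-methoxy-3,4-dihydro-2H-chromen-2-yl]phenyl acetate (2,4-trans), via chroman-4-yl cation 13 (not isolated)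
Conditions: TMSOTf (0.3 equiv), 12 (2.5 equiv), CH2Cl2, −78 → −40 °C; aq. NaHCO3
Reagents that add atoms: none
Why: TMSOTf ionises either C4 epimer of 9 to the same benzylic cation 13, stabilised by O1 (through C8a), the C5 benzyloxy group and the C7 methoxy group of ring A (an O-alkylated ortho-quinone methide); the silyl dienol ether 12 attacks it through its terminal CH2 and loss of the silyl group leaves the enone. The closest known reaction type is the Lewis-acid-mediated C4 substitution of flavan-4-ols and 4-alkoxyflavans by allylsilanes and silyl enol ethers (a Mukaiyama-type SN1 alkylation). No ring is closed. The new C4 stereocentre is controlled by C2: the cation adopts a half-chair with the 2-aryl group pseudo-equatorial and the nucleophile enters pseudo-axially on the face anti to it, which also places the new substituent pseudo-axial, away from the peri C5 benzyloxy group, so the 2,4-trans isomer should dominate. The step needs facial selectivity, C-alkylation at the CH2 terminus of 12, and substitution in preference to loss of H3 (2H-chromene formation); low temperature, the excess of nucleophilic diene and the electron-poor 4-acetoxyphenyl group at C2, which keeps the C2–O1 bond from ionising, should secure them.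

Step 9
Reactants: 14 4-[(2R,4R)-8-acetyl-4-[(3E)-4-(4-acetoxyphenyl)-2-oxobut-3-en-1-yl]-5-(benzyloxy)-7-methoxy-3,4-dihydro-2H-chromen-2-yl]phenyl acetate
Product: 15 4-[(2R,4S)-8-acetyl-4-[(2S,3E)-4-(4-acetoxyphenyl)-2-hydroxybut-3-en-1-yl]-5-(benzyloxy)-7-methoxy-3,4-dihydro-2H-chromen-2-yl]phenyl acetate
Conditions: (R)-Me-CBS [(R)-1-methyl-3,3-diphenyltetrahydro-1H,3H-pyrrolo[1,2-c][1,3,2]oxazaborole] (0.2 equiv), catecholborane, toluene, −78 °C; MeOH
Reagents that add atoms: none
Why: Corey–Bakshi–Shibata 1,2-reduction in which the alkenyl group acts as the large substituent, so the (R)-catalyst should give the (S)-allylic alcohol (the later (R)-carbinol), while the di-ortho-substituted, electron-rich 8-acetyl group is too hindered to compete at −78 °C.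

Step 10
Reactants: 15 4-[(2R,4S)-8-acetyl-4-[(2S,3E)-4-(4-acetoxyphenyl)-2-hydroxybut-3-en-1-yl]-5-(benzyloxy)-7-methoxy-3,4-dihydro-2H-chromen-2-yl]phenyl acetate
Product: 16 4-[(2R,4S)-4-[(2R)-4-(4-acetoxyphenyl)-2-hydroxybutyl]-8-acetyl-5-hydroxy-7-methoxy-3,4-dihydro-2H-chromen-2-yl]phenyl acetate
Conditions: H2 (1 atm), 10% Pd/C, EtOAc, 25 °C
Reagents that add atoms: none
Why: Heterogeneous hydrogenation saturates the disubstituted alkene and hydrogenolyses the C5 benzyl ether in one operation, leaving the aryl acetates, the hindered aryl ketone and all three stereocentres untouched.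

Step 11
Reactants: 16 4-[(2R,4S)-4-[(2R)-4-(4-acetoxyphenyl)-2-hydroxybutyl]-8-acetyl-5-hydroxy-7-methoxy-3,4-dihydro-2H-chromen-2-yl]phenyl acetate; 3 4-formylphenyl acetate
Product: 18 4-[(1E)-3-[(2R,4S)-2-(4-acetoxyphenyl)-4-[(2R)-4-(4-acetoxyphenyl)-2-hydroxybutyl]-5-hydroxy-7-methoxy-3,4-dihydro-2H-chromen-8-yl]-3-oxoprop-1-en-1-yl]phenyl acetate, via aldol adduct 17 (not isolated)
Conditions: 3 (1.5 equiv), BF3·OEt2, 1,4-dioxane, 25 °C
Reagents that add atoms: none
Why: BF3-mediated Claisen–Schmidt condensation (aldol addition, then dehydration to the (E)-enone) tolerates aryl acetates, and the 4-acetoxyphenyl group at C2 keeps the C2–O1 bond from ionising under the Lewis acid.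

Step 12
Reactants: 18 4-[(1E)-3-[(2R,4S)-2-(4-acetoxyphenyl)-4-[(2R)-4-(4-acetoxyphenyl)-2-hydroxybutyl]-5-hydroxy-7-methoxy-3,4-dihydro-2H-chromen-8-yl]-3-oxoprop-1-en-1-yl]phenyl acetate
Product: 19 CNP0102599.2, (2E)-1-[(2R,4S)-5-hydroxy-4-[(2R)-2-hydroxy-4-(4-hydroxyphenyl)butyl]-2-(4-hydroxyphenyl)-7-methoxy-3,4-dihydro-2H-chromen-8-yl]-3-(4-hydroxyphenyl)prop-2-en-1-one
Conditions: NH4OAc, MeOH/H2O (4:1), 25 °C
Reagents that add atoms: none
Why: Ammonium acetate-mediated solvolysis cleaves the three aryl acetates under neutral conditions, so neither acid nor base can open the chroman at C2 through a para-quinone methide and epimerise it.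

**Compound list**

1 | 1-(2,4-dihydroxy-6-methoxyphenyl)ethan-1-one | COc1cc(O)cc(O)c1C(C)=O | starting material
2 | 1-[4-(benzyloxy)-2-hydroxy-6-methoxyphenyl]ethan-1-one | COc1cc(OCc2ccccc2)cc(O)c1C(C)=O | intermediate
3 | 4-formylphenyl acetate | CC(=O)Oc1ccc(C=O)cc1 | starting material
4 | 4-[(1S)-1-[(4,4,5,5-tetramethyl-1,3,2-dioxaborolan-2-yl)oxy]but-3-en-1-yl]phenyl acetate (formed in the flask) | C=CC[C@H](OB1OC(C)(C)C(C)(C)O1)c1ccc(OC(C)=O)cc1 | intermediate
5 | 4-[(1S)-1-hydroxybut-3-en-1-yl]phenyl acetate | C=CC[C@H](O)c1ccc(OC(C)=O)cc1 | intermediate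
6 | 4-[(1R)-1-[2-acetyl-5-(benzyloxy)-3-methoxyphenoxy]but-3-en-1-yl]phenyl acetate | C=CC[C@@H](Oc1cc(OCc2ccccc2)cc(OC)c1C(C)=O)c1ccc(OC(C)=O)cc1 | intermediate
7 | 4-[(1R)-1-[2-acetyl-5-(benzyloxy)-3-methoxyphenoxy]-2-(1,2,4-trioxolan-3-yl)ethyl]phenyl acetate (secondary ozonide, formed in the flask) | O1OC(C[C@@H](Oc2cc(OCc3ccccc3)cc(OC)c2C(C)=O)c2ccc(OC(C)=O)cc2)OC1 | intermediate
8 | 4-[(1R)-1-[2-acetyl-5-(benzyloxy)-3-methoxyphenoxy]-3-oxopropyl]phenyl acetate | O=CC[C@@H](Oc1cc(OCc2ccccc2)cc(OC)c1C(C)=O)c1ccc(OC(C)=O)cc1 | intermediate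
9 | 4-[(2R)-8-acetyl-5-(benzyloxy)-4-hydroxy-7-methoxy-3,4-dihydro-2H-chromen-2-yl]phenyl acetate (both C4 epimers) | COc1cc(OCc2ccccc2)c2c(c1C(C)=O)O[C@@H](c1ccc(OC(C)=O)cc1)CC2O | intermediate
10 | (3E)-4-(4-hydroxyphenyl)but-3-en-2-one | CC(=O)/C=C/c1ccc(O)cc1 | starting material
11 | 4-[(1E)-3-oxobut-1-en-1-yl]phenyl acetate | CC(=O)/C=C/c1ccc(OC(C)=O)cc1 | intermediate
12 | 4-[(1E)-3-[(tert-butyldimethylsilyl)oxy]buta-1,3-dien-1-yl]phenyl acetate | C=C(O[Si](C)(C)C(C)(C)C)/C=C/c1ccc(OC(C)=O)cc1 | intermediate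
13 | (2R)-2-(4-acetoxyphenyl)-8-acetyl-5-(benzyloxy)-7-methoxy-3,4-dihydro-2H-chromen-4-ylium (formed in the flask) | COc1cc(OCc2ccccc2)c2c(c1C(C)=O)O[C@@H](c1ccc(OC(C)=O)cc1)C[CH+]2 | intermediate
14 | 4-[(2R,4R)-8-acetyl-4-[(3E)-4-(4-acetoxyphenyl)-2-oxobut-3-en-1-yl]-5-(benzyloxy)-7-methoxy-3,4-dihydro-2H-chromen-2-yl]phenyl acetate | COc1cc(OCc2ccccc2)c2c(c1C(C)=O)O[C@@H](c1ccc(OC(C)=O)cc1)C[C@@H]2CC(=O)/C=C/c1ccc(OC(C)=O)cc1 | intermediate
15 | 4-[(2R,4S)-8-acetyl-4-[(2S,3E)-4-(4-acetoxyphenyl)-2-hydroxybut-3-en-1-yl]-5-(benzyloxy)-7-methoxy-3,4-dihydro-2H-chromen-2-yl]phenyl acetate | COc1cc(OCc2ccccc2)c2c(c1C(C)=O)O[C@@H](c1ccc(OC(C)=O)cc1)C[C@@H]2C[C@H](O)/C=C/c1ccc(OC(C)=O)cc1 | intermediate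
16 | 4-[(2R,4S)-4-[(2R)-4-(4-acetoxyphenyl)-2-hydroxybutyl]-8-acetyl-5-hydroxy-7-methoxy-3,4-dihydro-2H-chromen-2-yl]phenyl acetate | COc1cc(O)c2c(c1C(C)=O)O[C@@H](c1ccc(OC(C)=O)cc1)C[C@@H]2C[C@H](O)CCc1ccc(OC(C)=O)cc1 | intermediate
17 | 4-[3-[(2R,4S)-2-(4-acetoxyphenyl)-4-[(2R)-4-(4-acetoxyphenyl)-2-hydroxybutyl]-5-hydroxy-7-methoxy-3,4-dihydro-2H-chromen-8-yl]-1-hydroxy-3-oxopropyl]phenyl acetate (aldol adduct, formed in the flask) | COc1cc(O)c2c(c1C(=O)CC(O)c1ccc(OC(C)=O)cc1)O[C@@H](c1ccc(OC(C)=O)cc1)C[C@@H]2C[C@H](O)CCc1ccc(OC(C)=O)cc1 | intermediate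
18 | 4-[(1E)-3-[(2R,4S)-2-(4-acetoxyphenyl)-4-[(2R)-4-(4-acetoxyphenyl)-2-hydroxybutyl]-5-hydroxy-7-methoxy-3,4-dihydro-2H-chromen-8-yl]-3-oxoprop-1-en-1-yl]phenyl acetate | COc1cc(O)c2c(c1C(=O)/C=C/c1ccc(OC(C)=O)cc1)O[C@@H](c1ccc(OC(C)=O)cc1)C[C@@H]2C[C@H](O)CCc1ccc(OC(C)=O)cc1 | intermediate
19 | CNP0102599.2, (2E)-1-[(2R,4S)-5-hydroxy-4-[(2R)-2-hydroxy-4-(4-hydroxyphenyl)butyl]-2-(4-hydroxyphenyl)-7-methoxy-3,4-dihydro-2H-chromen-8-yl]-3-(4-hydroxyphenyl)prop-2-en-1-one | COc1cc(O)c2c(c1C(=O)/C=C/c1ccc(O)cc1)O[C@@H](c1ccc(O)cc1)C[C@@H]2C[C@H](O)CCc1ccc(O)cc1 | target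

**Count**

Total steps: 12. Longest linear sequence: 9 steps (steps 2, 3, 4, 5, 8, 9, 10, 11, 12).

**Steps most likely to fail, with fallbacks**

Step 8. The cation may lose H3 to give a 2H-chromene faster than it is captured, or the facial selectivity of the capture may be poor. The fallback joins the same two halves before the chroman exists. It sets out from aldehyde 8 and diene 12: a Mukaiyama aldol addition (BF3·OEt2, CH2Cl2, −78 °C, where ring closure of 8 is slow) forms the same carbon–carbon bond and should give the β-hydroxy enone F1. Acid-catalysed dehydration (TsOH, toluene, 50 °C) should then give the cross-conjugated dienone F2. A Sc(OTf)3-catalysed intramolecular Friedel–Crafts conjugate addition of ring A to the alkyl-substituted β-carbon (six-membered ring closure) closes the chroman and comes back to the route at 14; the peri benzyloxy group should again favour the pseudo-axial side chain.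

Step 5. The β-aryloxy aldehyde may eliminate the aryloxide before ring closure, or the benzylic alcohol formed may ionise further and oligomerise. The fallback closes the ring at the acyl oxidation level. It sets out from 8: Pinnick oxidation (NaClO2, NaH2PO4, 2-methylbut-2-ene, t-BuOH/H2O) should give the acid F3, and intramolecular Friedel–Crafts acylation (TFAA, CH2Cl2, 0 °C) the flavanone F4. Luche reduction (NaBH4, CeCl3·7H2O, MeOH/THF, −40 °C) of the chromanone carbonyl, which is more accessible than the di-ortho-substituted 8-acetyl group, comes back to the route at 9.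

Step 11. Condensation at the hindered, di-ortho-substituted aryl methyl ketone may be too slow under Lewis-acid conditions, so that side reactions of the aldehyde with the free phenol or alcohol take over. The fallback uses a base-mediated condensation on allyl-protected material. It sets out from 16: neutral deacetylation (NH4OAc, MeOH/H2O) should give the triphenol F5, and allyl bromide with K2CO3 in acetone the tris(allyl ether) F6. Claisen–Schmidt condensation with 4-(allyloxy)benzaldehyde (KOH, EtOH, 25 °C) should give the tetra-allyl chalcone F7, in which the alkylated 4'-oxygen protects C2 from base. Neutral deallylation (Pd(PPh3)4, morpholine, THF, 25 °C) comes back to the route at 19.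

**Further compounds**

F1 | step 8 | 4-[(1R,6E)-7-(4-acetoxyphenyl)-1-[2-acetyl-5-(benzyloxy)-3-methoxyphenoxy]-3-hydroxy-5-oxohept-6-en-1-yl]phenyl acetate (C3 epimers) | CC(=O)Oc1ccc(/C=C/C(=O)CC(O)C[C@@H](Oc2cc(OCc3ccccc3)cc(OC)c2C(C)=O)c2ccc(OC(C)=O)cc2)cc1
F2 | step 8 | 4-[(1R,3E,6E)-7-(4-acetoxyphenyl)-1-[2-acetyl-5-(benzyloxy)-3-methoxyphenoxy]-5-oxohepta-3,6-dien-1-yl]phenyl acetate | CC(=O)Oc1ccc(/C=C/C(=O)/C=C/C[C@@H](Oc2cc(OCc3ccccc3)cc(OC)c2C(C)=O)c2ccc(OC(C)=O)cc2)cc1
F3 | step 5 | (3R)-3-(4-acetoxyphenyl)-3-[2-acetyl-5-(benzyloxy)-3-methoxyphenoxy]propanoic acid | OC(=O)C[C@@H](Oc1cc(OCc2ccccc2)cc(OC)c1C(C)=O)c1ccc(OC(C)=O)cc1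
F4 | step 5 | 4-[(2R)-8-acetyl-5-(benzyloxy)-7-methoxy-4-oxo-3,4-dihydro-2H-chromen-2-yl]phenyl acetate | COc1cc(OCc2ccccc2)c2c(c1C(C)=O)O[C@@H](c1ccc(OC(C)=O)cc1)CC2=O
F5 | step 11 | 1-[(2R,4S)-5-hydroxy-4-[(2R)-2-hydroxy-4-(4-hydroxyphenyl)butyl]-2-(4-hydroxyphenyl)-7-methoxy-3,4-dihydro-2H-chromen-8-yl]ethan-1-one | COc1cc(O)c2c(c1C(C)=O)O[C@@H](c1ccc(O)cc1)C[C@@H]2C[C@H](O)CCc1ccc(O)cc1
F6 | step 11 | 1-[(2R,4S)-5-(allyloxy)-2-[4-(allyloxy)phenyl]-4-[(2R)-4-[4-(allyloxy)phenyl]-2-hydroxybutyl]-7-methoxy-3,4-dihydro-2H-chromen-8-yl]ethan-1-one | COc1cc(OCC=C)c2c(c1C(C)=O)O[C@@H](c1ccc(OCC=C)cc1)C[C@@H]2C[C@H](O)CCc1ccc(OCC=C)cc1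
F7 | step 11 | (2E)-1-[(2R,4S)-5-(allyloxy)-2-[4-(allyloxy)phenyl]-4-[(2R)-4-[4-(allyloxy)phenyl]-2-hydroxybutyl]-7-methoxy-3,4-dihydro-2H-chromen-8-yl]-3-[4-(allyloxy)phenyl]prop-2-en-1-one | COc1cc(OCC=C)c2c(c1C(=O)/C=C/c1ccc(OCC=C)cc1)O[C@@H](c1ccc(OCC=C)cc1)C[C@@H]2C[C@H](O)CCc1ccc(OCC=C)cc1
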